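The target is cut at both ArCH2–aryl bonds of the central phenol ring B (C1 phenethyl, C2 and C6 4-hydroxybenzyl, C5 OH). C6 lies ortho and C2 para to the C5 oxygen, so a single phenoxide can turn both benzylic carbons, one after the other, into quinone methide acceptors. In one flask, the precursor phenol, which carries pivaloyloxymethyl groups at these two positions and the benzyl-protected ring A phenethyl chain between them, takes two 4-benzyloxyphenyl groups from two equivalents of the aryl Grignard reagent and forms both diarylmethane bonds. The precursor comes from dimethyl 4-hydroxyisophthalate by magnesiation–iodination between the esters, B-alkyl Suzuki coupling and ester-to-pivalate adjustment; hydrogenolysis ends the route.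

Key step: step 10

Assumption: the tetrahydropyranyl (THP) acetal carbon is formed as a racemate; it is the only stereocentre in the route, is removed in step 8, and the target is achiral.
Assumption: the phenol is masked as a THP acetal so that it can be freed by a pyridinium salt in the presence of the acid-labile ortho/para-oxygenated benzylic pivalates.

Step 1
Reactants: 1 3-hydroxy-5-methoxybenzaldehyde
Product: 2 3-(benzyloxy)-5-methoxybenzaldehyde
Conditions: BnBr (1.1 equiv), K2CO3 (1.5 equiv), DMF, rt
Reagents that add atoms: benzyl bromide, BrCc1ccccc1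
Why: Williamson ether synthesis on the only acidic OH should give the benzyl ether that keeps ring A from acting as a phenoxide nucleophile in step 10 and falls off in the final hydrogenolysis.

Step 2
Reactants: 2 3-(benzyloxy)-5-methoxybenzaldehyde
Product: 3 1-(benzyloxy)-3-ethenyl-5-methoxybenzene
Conditions: Ph3PCH3Br (1.3 equiv), KOtBu (1.25 equiv), THF, 0 °C → rt
Reagents that add atoms: methyltriphenylphosphonium bromide, C[P+](c1ccccc1)(c1ccccc1)c1ccccc1.[Br-]
Why: Wittig methylenation of a non-enolisable aryl aldehyde should give the styrene cleanly.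

Step 3
Reactants: 4 dimethyl 4-hydroxyisophthalate
Product: 5 dimethyl 4-(tetrahydro-2H-pyran-2-yloxy)isophthalate (racemic)
Conditions: 3,4-dihydro-2H-pyran (3 equiv), PPTS (0.1 equiv), CH2Cl2, rt → 40 °C
Reagents that add atoms: 3,4-dihydro-2H-pyran, C1=COCCC1
Why: Acid-catalysed addition of the phenol to the enol ether (tetrahydropyranylation) masks the acidic OH for the metalation; the acetal carbon forms as a racemate without control, which is harmless.

Step 4
Reactants: 5 dimethyl 4-(tetrahydro-2H-pyran-2-yloxy)isophthalate (racemic)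
Product: 7 dimethyl 2-iodo-4-(tetrahydro-2H-pyran-2-yloxy)isophthalate (racemic), via arylmagnesium chloride 6 (not isolated)
Conditions: TMPMgCl·LiCl (1.2 equiv), THF, −20 → 0 °C; then I2 (1.3 equiv), THF, −20 °C → rt
Reagents that add atoms: iodine, II
Why: Directed ortho-magnesiation with the hindered magnesium amide should remove the C2 hydrogen, which is the most acidic ring hydrogen because both flanking ester carbonyls acidify it and chelate magnesium, without addition to the esters, and iodinolysis of the aryl–magnesium bond then places iodine at C2.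

Step 5
Reactants: 3 1-(benzyloxy)-3-ethenyl-5-methoxybenzene; 7 dimethyl 2-iodo-4-(tetrahydro-2H-pyran-2-yloxy)isophthalate (racemic)
Product: 9 dimethyl 2-{2-[3-(benzyloxy)-5-methoxyphenyl]ethyl}-4-(tetrahydro-2H-pyran-2-yloxy)isophthalate (racemic), via B-alkyl-9-BBN adduct 8 (not isolated)
Conditions: 3 (1.3 equiv), 9-BBN dimer (0.65 equiv), THF, 0 °C → rt; then 7, Pd(OAc)2 (5 mol %), SPhos (10 mol %), 3 M aq. K3PO4 (3 equiv), THF, 60 °C
Reagents that add atoms: none
Why: Anti-Markovnikov hydroboration of the styrene followed by B-alkyl Suzuki–Miyaura coupling should join the fragments, since the electron-poor aryl iodide adds readily to zerovalent palladium and the bulky electron-rich biaryl phosphine carries the coupling at the doubly ortho-substituted carbon while esters, acetal and benzyl ether stay inert.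

Step 6
Reactants: 9 dimethyl 2-{2-[3-(benzyloxy)-5-methoxyphenyl]ethyl}-4-(tetrahydro-2H-pyran-2-yloxy)isophthalate (racemic)
Product: 10 [2-{2-[3-(benzyloxy)-5-methoxyphenyl]ethyl}-4-(tetrahydro-2H-pyran-2-yloxy)-1,3-phenylene]dimethanol (racemic)
Conditions: LiAlH4 (2.5 equiv), THF, 0 °C → rt; aqueous NaOH work-up
Reagents that add atoms: none
Why: Hydride reduction of both aryl methyl esters to benzylic alcohols should proceed while the acetal, benzyl ether and methyl ether are untouched by LiAlH4.

Step 7
Reactants: 10 [2-{2-[3-(benzyloxy)-5-methoxyphenyl]ethyl}-4-(tetrahydro-2H-pyran-2-yloxy)-1,3-phenylene]dimethanol (racemic)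
Product: 11 [2-{2-[3-(benzyloxy)-5-methoxyphenyl]ethyl}-4-(tetrahydro-2H-pyran-2-yloxy)-1,3-phenylene]bis(methylene) bis(2,2-dimethylpropanoate) (racemic)
Conditions: PivCl (3 equiv), pyridine (6 equiv), DMAP (0.1 equiv), CH2Cl2, 0 °C → rt
Reagents that add atoms: pivaloyl chloride (two equivalents incorporated), CC(C)(C)C(=O)Cl
Why: DMAP-catalysed acylation of the two primary benzylic alcohols should be unambiguous because the phenol is still masked, and excess pyridine keeps the acetal from acid.

Step 8
Reactants: 11 [2-{2-[3-(benzyloxy)-5-methoxyphenyl]ethyl}-4-(tetrahydro-2H-pyran-2-yloxy)-1,3-phenylene]bis(methylene) bis(2,2-dimethylpropanoate) (racemic)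
Product: 12 3-{2-[3-(benzyloxy)-5-methoxyphenyl]ethyl}-2,4-bis(pivaloyloxymethyl)phenol
Conditions: PPTS (0.2 equiv), MeOH/CH2Cl2 1:1, 0 °C → rt; pH 7 buffer work-up, no basic wash; used promptly
Reagents that add atoms: none
Why: Acid-catalysed transacetalisation of the aryl THP acetal to methanol should free the phenol under a pyridinium salt that is too weak an acid to ionise the benzylic pivalates and never basic, so no phenoxide and no quinone methide can arise before step 10.

Step 9
Reactants: 13 1-(benzyloxy)-4-bromobenzene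
Product: 14 [4-(benzyloxy)phenyl]magnesium bromide (THF solution, titrated and used directly)
Conditions: Mg turnings (1.2 equiv), I2 (one crystal), THF, rt → 40 °C
Reagents that add atoms: magnesium, [Mg]
Why: Grignard formation by magnesium insertion into the aryl C–Br bond is routine for this aryl bromide, and the benzyl ether is inert to it.

Step 10
Reactants: 12 3-{2-[3-(benzyloxy)-5-methoxyphenyl]ethyl}-2,4-bis(pivaloyloxymethyl)phenol; 14 [4-(benzyloxy)phenyl]magnesium bromide (three equivalents consumed: one as base, two as aryl donors)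
Product: 19 2,4-bis[4-(benzyloxy)benzyl]-3-{2-[3-(benzyloxy)-5-methoxyphenyl]ethyl}phenol, via bromomagnesium phenoxide 15 (not isolated), via ortho-quinone methide 16 (not isolated), via monoarylated phenoxide 17 (not isolated), via para-quinone methide 18 (not isolated)
Conditions: 12 in THF added slowly to 14 (4.5 equiv) in THF at −78 °C; → rt (40 °C if the second elimination lags); 1 M aq. HCl, 0 °C
Reagents that add atoms: [4-(benzyloxy)phenyl]magnesium bromide (the second aryl-donating equivalent of 14, which supplies the second 4-benzyloxyphenyl group), Br[Mg]c1ccc(OCc2ccccc2)cc1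
Why: One equivalent of 14 deprotonates the phenol, and magnesium phenoxide 15 expels the neighbouring, magnesium-chelated pivalate (1,4-elimination) to give ortho-quinone methide 16, whose exocyclic methylene takes an aryl group from a second equivalent of 14 by 1,4-addition and so regenerates a phenoxide (17). Phenoxide 17 then ejects the para pivalate by vinylogous 1,6-elimination to para-quinone methide 18, and 1,6-addition of an aryl group from a third equivalent of 14 gives the phenoxide of 19; if the para pivalate leaves first the same product results. The closest known reaction type is base-triggered generation of ortho- and para-quinone methides from (acyloxymethyl)phenols with in situ conjugate addition of Grignard reagents, here run twice in succession in one flask. No ring is closed and no stereocentre is created. The step needs attack at the methylene carbons and not at the ester carbonyls, which the tert-butyl shielding of the pivalates, the low starting temperature and the rearomatisation that drives each conjugate addition should secure, and it needs a defined site on the incoming arene, which is fixed because the carbon bound to magnesium is the nucleophile. Keeping 14 in excess throughout (inverse addition) and having ring A as a benzyl ether, not a phenoxide, should keep the quinone methides from being trapped by ring A or by another phenoxide.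

Step 11
Reactants: 19 2,4-bis[4-(benzyloxy)benzyl]-3-{2-[3-(benzyloxy)-5-methoxyphenyl]ethyl}phenol
Product: 20 2,4-bis(4-hydroxybenzyl)-3-[2-(3-hydroxy-5-methoxyphenyl)ethyl]phenol
Conditions: H2 (1 atm), Pd/C (10 wt % palladium on carbon), EtOAc/MeOH, rt
Reagents that add atoms: none
Why: Catalytic hydrogenolysis should cleave the three aryl benzyl ethers, while the diarylmethane and bibenzyl C–C bonds and the aryl methyl ether are stable under these conditions.

Compound list
1 | 3-hydroxy-5-methoxybenzaldehyde | COc1cc(O)cc(C=O)c1 | starting material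
2 | 3-(benzyloxy)-5-methoxybenzaldehyde | COc1cc(OCc2ccccc2)cc(C=O)c1 | intermediate
3 | 1-(benzyloxy)-3-ethenyl-5-methoxybenzene | COc1cc(OCc2ccccc2)cc(C=C)c1 | intermediate
4 | dimethyl 4-hydroxyisophthalate | COC(=O)c1ccc(O)c(C(=O)OC)c1 | starting material
5 | dimethyl 4-(tetrahydro-2H-pyran-2-yloxy)isophthalate (racemic) | COC(=O)c1ccc(OC2CCCCO2)c(C(=O)OC)c1 | intermediate
6 | [2,6-bis(methoxycarbonyl)-3-(tetrahydro-2H-pyran-2-yloxy)phenyl]magnesium chloride (LiCl complex, racemic) | COC(=O)c1ccc(OC2CCCCO2)c(C(=O)OC)c1[Mg]Cl | intermediate (not isolated)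
7 | dimethyl 2-iodo-4-(tetrahydro-2H-pyran-2-yloxy)isophthalate (racemic) | COC(=O)c1ccc(OC2CCCCO2)c(C(=O)OC)c1I | intermediate
8 | 9-{2-[3-(benzyloxy)-5-methoxyphenyl]ethyl}-9-borabicyclo[3.3.1]nonane | COc1cc(OCc2ccccc2)cc(CCB2C3CCCC2CCC3)c1 | intermediate (not isolated)
9 | dimethyl 2-{2-[3-(benzyloxy)-5-methoxyphenyl]ethyl}-4-(tetrahydro-2H-pyran-2-yloxy)isophthalate (racemic) | COC(=O)c1ccc(OC2CCCCO2)c(C(=O)OC)c1CCc1cc(OC)cc(OCc2ccccc2)c1 | intermediate
10 | [2-{2-[3-(benzyloxy)-5-methoxyphenyl]ethyl}-4-(tetrahydro-2H-pyran-2-yloxy)-1,3-phenylene]dimethanol (racemic) | OCc1ccc(OC2CCCCO2)c(CO)c1CCc1cc(OC)cc(OCc2ccccc2)c1 | intermediate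
11 | [2-{2-[3-(benzyloxy)-5-methoxyphenyl]ethyl}-4-(tetrahydro-2H-pyran-2-yloxy)-1,3-phenylene]bis(methylene) bis(2,2-dimethylpropanoate) (racemic) | CC(C)(C)C(=O)OCc1ccc(OC2CCCCO2)c(COC(=O)C(C)(C)C)c1CCc1cc(OC)cc(OCc2ccccc2)c1 | intermediate
12 | 3-{2-[3-(benzyloxy)-5-methoxyphenyl]ethyl}-2,4-bis(pivaloyloxymethyl)phenol | COc1cc(OCc2ccccc2)cc(CCc2c(COC(=O)C(C)(C)C)ccc(O)c2COC(=O)C(C)(C)C)c1 | intermediate
13 | 1-(benzyloxy)-4-bromobenzene | Brc1ccc(OCc2ccccc2)cc1 | starting material
14 | [4-(benzyloxy)phenyl]magnesium bromide | Br[Mg]c1ccc(OCc2ccccc2)cc1 | intermediate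
15 | bromomagnesium 3-{2-[3-(benzyloxy)-5-methoxyphenyl]ethyl}-2,4-bis(pivaloyloxymethyl)phenoxide | COc1cc(OCc2ccccc2)cc(CCc2c(COC(=O)C(C)(C)C)ccc(O[Mg]Br)c2COC(=O)C(C)(C)C)c1 | intermediate (not isolated)
16 | 5-{2-[3-(benzyloxy)-5-methoxyphenyl]ethyl}-6-methylidene-4-(pivaloyloxymethyl)cyclohexa-2,4-dien-1-one | C=C1C(=O)C=CC(COC(=O)C(C)(C)C)=C1CCc1cc(OC)cc(OCc2ccccc2)c1 | intermediate (not isolated)
17 | bromomagnesium 2-[4-(benzyloxy)benzyl]-3-{2-[3-(benzyloxy)-5-methoxyphenyl]ethyl}-4-(pivaloyloxymethyl)phenoxide | COc1cc(OCc2ccccc2)cc(CCc2c(COC(=O)C(C)(C)C)ccc(O[Mg]Br)c2Cc2ccc(OCc3ccccc3)cc2)c1 | intermediate (not isolated)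
18 | 2-[4-(benzyloxy)benzyl]-3-{2-[3-(benzyloxy)-5-methoxyphenyl]ethyl}-4-methylidenecyclohexa-2,5-dien-1-one | C=C1C=CC(=O)C(Cc2ccc(OCc3ccccc3)cc2)=C1CCc1cc(OC)cc(OCc2ccccc2)c1 | intermediate (not isolated)
19 | 2,4-bis[4-(benzyloxy)benzyl]-3-{2-[3-(benzyloxy)-5-methoxyphenyl]ethyl}phenol | COc1cc(OCc2ccccc2)cc(CCc2c(Cc3ccc(OCc4ccccc4)cc3)ccc(O)c2Cc2ccc(OCc3ccccc3)cc2)c1 | intermediate
20 | 2,4-bis(4-hydroxybenzyl)-3-[2-(3-hydroxy-5-methoxyphenyl)ethyl]phenol | COc1cc(O)cc(CCc2c(Cc3ccc(O)cc3)ccc(O)c2Cc2ccc(O)cc2)c1 | target

Total step count: 11. Longest linear sequence: 8 steps (4 → 5 → 7 → 9 → 10 → 11 → 12 → 19 → 20, steps 3, 4, 5, 6, 7, 8, 10 and 11).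

Steps most likely to fail

Step 10. The Grignard reagent may attack the pivalate carbonyls instead of the quinone methide carbons. The relay may stall after the first arylation if the magnesium phenoxide pushes out the para pivalate too slowly. The quinone methides may also oligomerise or be captured intramolecularly. The fallback sets out from diol 10 and comes back at 19, and makes both bonds by cross-coupling with no quinone methide. Diol 10 is acylated with methyl chloroformate and pyridine in CH2Cl2 to [2-{2-[3-(benzyloxy)-5-methoxyphenyl]ethyl}-4-(tetrahydro-2H-pyran-2-yloxy)-1,3-phenylene]bis(methylene) dimethyl bis(carbonate) F1. A palladium-catalysed benzylic Suzuki–Miyaura coupling with 4-(benzyloxy)phenylboronic acid ([Pd(C3H5)Cl]2, 1,5-bis(diphenylphosphino)pentane, K2CO3, DMF, 80 °C) should then give 2-{2,4-bis[4-(benzyloxy)benzyl]-3-{2-[3-(benzyloxy)-5-methoxyphenyl]ethyl}phenoxy}tetrahydro-2H-pyran F2. PPTS in MeOH frees the phenol to give 19; no benzylic ester is present at that stage.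

Step 8. The acid may ionise the ortho/para-oxygenated benzylic pivalates (methanolysis), or the freed phenol may lose pivalate during work-up and handling. The fallback sets out from 9 and comes back at 12, and never unmasks the phenol next to the pivalates. The THP group is removed at the diester stage (PPTS, MeOH, 40 °C), where nothing is acid-sensitive, to give dimethyl 2-{2-[3-(benzyloxy)-5-methoxyphenyl]ethyl}-4-hydroxyisophthalate F3. Reduction with LiAlH4 in THF and a neutral work-up gives 3-{2-[3-(benzyloxy)-5-methoxyphenyl]ethyl}-2,4-bis(hydroxymethyl)phenol F4. A Mitsunobu esterification with pivalic acid (PPh3, diisopropyl azodicarboxylate, THF, 0 °C) acylates alcoholic hydroxyls in preference to the phenolic one and should deliver 12.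

Step 5. Transmetalation of the alkylborane to the doubly ortho-substituted arylpalladium centre may be slow, so that protodeiodination and β-hydride loss take over. The fallback sets out from 7 and 3 and comes back at 9, forming the C–C bond at an sp2 carbon instead. A Heck reaction (Pd(OAc)2, P(o-tol)3, Et3N, DMF, 90 °C) should give dimethyl 2-{(E)-2-[3-(benzyloxy)-5-methoxyphenyl]ethenyl}-4-(tetrahydro-2H-pyran-2-yloxy)isophthalate F5. Diimide reduction of the stilbene double bond (TsNHNH2, NaOAc, THF/H2O, reflux) spares the benzyl ether, acetal and esters and gives 9.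

Further compounds
F1 | step 10 | [2-{2-[3-(benzyloxy)-5-methoxyphenyl]ethyl}-4-(tetrahydro-2H-pyran-2-yloxy)-1,3-phenylene]bis(methylene) dimethyl bis(carbonate) (racemic) | COC(=O)OCc1ccc(OC2CCCCO2)c(COC(=O)OC)c1CCc1cc(OC)cc(OCc2ccccc2)c1
F2 | step 10 | 2-{2,4-bis[4-(benzyloxy)benzyl]-3-{2-[3-(benzyloxy)-5-methoxyphenyl]ethyl}phenoxy}tetrahydro-2H-pyran (racemic) | COc1cc(OCc2ccccc2)cc(CCc2c(Cc3ccc(OCc4ccccc4)cc3)ccc(OC3CCCCO3)c2Cc2ccc(OCc3ccccc3)cc2)c1
F3 | step 8 | dimethyl 2-{2-[3-(benzyloxy)-5-methoxyphenyl]ethyl}-4-hydroxyisophthalate | COC(=O)c1ccc(O)c(C(=O)OC)c1CCc1cc(OC)cc(OCc2ccccc2)c1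
F4 | step 8 | 3-{2-[3-(benzyloxy)-5-methoxyphenyl]ethyl}-2,4-bis(hydroxymethyl)phenol | OCc1ccc(O)c(CO)c1CCc1cc(OC)cc(OCc2ccccc2)c1
F5 | step 5 | dimethyl 2-{(E)-2-[3-(benzyloxy)-5-methoxyphenyl]ethenyl}-4-(tetrahydro-2H-pyran-2-yloxy)isophthalate (racemic) | COC(=O)c1ccc(OC2CCCCO2)c(C(=O)OC)c1/C=C/c1cc(OC)cc(OCc2ccccc2)c1
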